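**Retrosynthetic overview**
- Feature: ring B is a 1,3,4-trisubstituted benzene. C4' (OMe) is para to C1', the carbon bonded to C2 of pyranone ring C, and C3' carries the (R)-2-hydroxy-3-methylbut-3-enyl chain. A 2-methoxy-3-alkylbuta-1,3-diene places exactly this pattern on a terminal alkyne.
- Key disconnection: C1'–C2' and C5'–C6' of ring B (Diels–Alder, then DDQ dehydrogenation). This leads back to a 2-ethynylchromone and an enantiopure diene.
- Dienophile: the alkyne comes from C2 zincation/iodination and Sonogashira coupling, and ring C from DMF-DMA closure of an o-hydroxyaryl MOM-oxymethyl ketone. The ketone comes from 3-hydroxy-4,5-dimethoxybenzaldehyde by Baeyer–Villiger oxidation and directed ortho-lithiation/Weinreb acylation.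
- Diene: Barbier 2-bromoallylation of methacrolein, Sharpless kinetic resolution (sets R), silylation, then Negishi coupling with 1-methoxyvinylzinc chloride.
- Ring order: A (purchased), C (step 8), B (steps 16 and 17). Fluoride and dilute acid then free the three hydroxy groups.

Key step: step 16

Assumption: 8, 9 and 10 are mixtures of both configurations at the THP acetal carbon, which is lost in step 7, and 12 is drawn without alkene geometry; neither affects the single stereocentre of the target.

Step 1
Reactants: 1 methyl glycolate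
Product: 2 methyl 2-(methoxymethoxy)acetate
Conditions: MOMCl, iPr2NEt, CH2Cl2, 0 °C to rt
Reagents that add atoms: chloromethyl methyl ether (MOMCl), COCCl
Why: MOM protection (O-alkylation of the primary alcohol with a hindered amine base) leaves the ester untouched.

Step 2
Reactants: 2 methyl 2-(methoxymethoxy)acetate
Product: 3 N-methoxy-2-(methoxymethoxy)-N-methylacetamide
Conditions: MeNH(OMe)·HCl, iPrMgCl, THF, −20 °C to 0 °C
Reagents that add atoms: N,O-dimethylhydroxylamine hydrochloride, CNOC.Cl
Why: Weinreb amide formation, in which the magnesium amide attacks the ester and the chelated adduct resists further addition.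

Step 3
Reactants: 4 3-hydroxy-4,5-dimethoxybenzaldehyde
Product: 5 3,4-dimethoxy-5-(triisopropylsilyloxy)benzaldehyde
Conditions: TIPSCl, imidazole, DMF, rt
Reagents that add atoms: triisopropylsilyl chloride, CC(C)[Si](Cl)(C(C)C)C(C)C
Why: Phenol silylation; the bulky, non-coordinating TIPS ether is chosen because it later screens the adjacent ring CH from lithiation and should survive base, mild acid and DDQ.

Step 4
Reactants: 5 3,4-dimethoxy-5-(triisopropylsilyloxy)benzaldehyde
Product: 7 3,4-dimethoxy-5-(triisopropylsilyloxy)phenol, via aryl formate 6 (not isolated)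
Conditions: mCPBA, CH2Cl2, 0 °C to rt; aq. NaHCO3 wash; then K2CO3 (cat.), MeOH, 0 °C
Reagents that add atoms: mCPBA, O=C(OO)c1cccc(Cl)c1
Why: Baeyer–Villiger (Dakin-type) oxidation, in which the electron-rich trialkoxyaryl group migrates in preference to hydride and the aryl formate is methanolysed much faster than the TIPS ether.

Step 5
Reactants: 7 3,4-dimethoxy-5-(triisopropylsilyloxy)phenol
Product: 8 2-[3,4-dimethoxy-5-(triisopropylsilyloxy)phenoxy]tetrahydro-2H-pyran
Conditions: 3,4-dihydro-2H-pyran, PPTS (cat.), CH2Cl2, rt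
Reagents that add atoms: 3,4-dihydro-2H-pyran, C1=COCCC1
Why: Acid-catalysed THP acetal formation gives a group that directs ortho-lithiation and can later be removed under milder acid than an alkyl MOM ether.

Step 6
Reactants: 8 2-[3,4-dimethoxy-5-(triisopropylsilyloxy)phenoxy]tetrahydro-2H-pyran; 3 N-methoxy-2-(methoxymethoxy)-N-methylacetamide
Product: 10 1-[2,3-dimethoxy-6-(tetrahydropyran-2-yloxy)-4-(triisopropylsilyloxy)phenyl]-2-(methoxymethoxy)ethanone, via aryllithium 9 (not isolated)
Conditions: n-BuLi, TMEDA, THF, −10 °C to 0 °C; then 3, −78 °C to 0 °C; aq. NH4Cl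
Reagents that add atoms: none
Why: Directed ortho-metalation followed by Weinreb ketone synthesis; the CH between OTHP and OMe is activated by two coordinating oxygens while the other CH is shielded by the TIPS ether, so the acyl carbon (future C4) should enter between the future O1 and the 5-OMe group without over-addition.

Step 7
Reactants: 10 1-[2,3-dimethoxy-6-(tetrahydropyran-2-yloxy)-4-(triisopropylsilyloxy)phenyl]-2-(methoxymethoxy)ethanone
Product: 11 1-[6-hydroxy-2,3-dimethoxy-4-(triisopropylsilyloxy)phenyl]-2-(methoxymethoxy)ethanone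
Conditions: PPTS (cat.), MeOH, 40 °C
Reagents that add atoms: none
Why: Transacetalisation of the aryl THP ether with methanol under conditions too mild to cleave the primary alkyl MOM ether or the aryl TIPS ether.

Step 8
Reactants: 11 1-[6-hydroxy-2,3-dimethoxy-4-(triisopropylsilyloxy)phenyl]-2-(methoxymethoxy)ethanone
Product: 13 5,6-dimethoxy-3-(methoxymethoxy)-7-(triisopropylsilyloxy)chromen-4-one, via enaminone 12 (not isolated)
Conditions: Me2NCH(OMe)2, toluene, 95 °C; then AcOH, 60 °C
Reagents that add atoms: N,N-dimethylformamide dimethyl acetal, COC(OC)N(C)C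
Why: Enaminone condensation at the alpha-CH2, then addition–elimination by the phenol with loss of dimethylamine, closes ring C as in the isoflavone and 3-alkoxychromone syntheses from 2-hydroxyaryl ketones.

Step 9
Reactants: 13 5,6-dimethoxy-3-(methoxymethoxy)-7-(triisopropylsilyloxy)chromen-4-one
Product: 15 2-iodo-5,6-dimethoxy-3-(methoxymethoxy)-7-(triisopropylsilyloxy)chromen-4-one, via 2-chromonylzinc chloride 14 (not isolated)
Conditions: TMPZnCl·LiCl, THF, 25 °C; then I2, THF, 0 °C
Reagents that add atoms: iodine, II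
Why: Directed C2 zincation of a chromone followed by iodinolysis; C2–H is the only pyranone CH, is acidified by O1 and guided by the MOM oxygens, and the mild zinc amide does not add to the carbonyl.

Step 10
Reactants: 15 2-iodo-5,6-dimethoxy-3-(methoxymethoxy)-7-(triisopropylsilyloxy)chromen-4-one; 16 ethynyltrimethylsilane
Product: 17 5,6-dimethoxy-3-(methoxymethoxy)-7-(triisopropylsilyloxy)-2-[(trimethylsilyl)ethynyl]chromen-4-one
Conditions: PdCl2(PPh3)2 (3 mol %), CuI (5 mol %), Et3N, THF, rt
Reagents that add atoms: none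
Why: Sonogashira coupling; the electron-poor alkenyl iodide should undergo oxidative addition at room temperature, and a tertiary amine cannot displace iodide at C2 by addition–elimination.

Step 11
Reactants: 17 5,6-dimethoxy-3-(methoxymethoxy)-7-(triisopropylsilyloxy)-2-[(trimethylsilyl)ethynyl]chromen-4-one
Product: 18 2-ethynyl-5,6-dimethoxy-3-(methoxymethoxy)-7-(triisopropylsilyloxy)chromen-4-one
Conditions: AgNO3 (10 mol %), acetone–H2O, rt, dark
Reagents that add atoms: none
Why: Silver-catalysed protiodesilylation of a trimethylsilylalkyne runs at neutral pH, so the aryl TIPS ether is kept and no fluoride or alkoxide is present to add to the electrophilic enyne.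

Step 12
Reactants: 19 methacrolein; 20 2,3-dibromopropene
Product: 22 rac-5-bromo-2-methylhexa-1,5-dien-3-ol, via bis(2-bromoallyl)tin dibromide 21 (not isolated)
Conditions: Sn powder, HBr (cat.), Et2O–H2O, rt
Reagents that add atoms: none
Why: Barbier-type allylation; tin inserts only into the allylic C–Br bond and the allyltin species adds 1,2 to the enal, leaving the vinyl bromide intact and giving the carbinol centre as a racemate.

Step 13
Reactants: 22 rac-5-bromo-2-methylhexa-1,5-dien-3-ol
Product: 23 (R)-5-bromo-2-methylhexa-1,5-dien-3-ol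
Conditions: Ti(OiPr)4 (cat.), L-(+)-DIPT (cat.), t-BuOOH (0.6 equiv), 4 Å MS, CH2Cl2, −20 °C
Reagents that add atoms: none
Why: Sharpless kinetic resolution; with L-(+)-DIPT the (S)-allylic alcohol is epoxidised much faster, so running just past half conversion should leave the (R)-alcohol in high enantiomeric purity, and the electron-poor homoallylic vinyl bromide is not epoxidised.

Step 14
Reactants: 23 (R)-5-bromo-2-methylhexa-1,5-dien-3-ol
Product: 24 (R)-(5-bromo-2-methylhexa-1,5-dien-3-yloxy)triethylsilane
Conditions: TESCl, imidazole, CH2Cl2, 0 °C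
Reagents that add atoms: triethylsilyl chloride, CC[Si](Cl)(CC)CC
Why: Silylation on oxygen does not touch the C–O bond of the stereocentre and masks the alcohol from the organozinc reagent, the lanthanide additive and DDQ.

Step 15
Reactants: 24 (R)-(5-bromo-2-methylhexa-1,5-dien-3-yloxy)triethylsilane; 25 methyl vinyl ether
Product: 28 (R)-2-methoxy-3-[3-methyl-2-(triethylsilyloxy)but-3-enyl]buta-1,3-diene, via 1-methoxyvinyllithium 26 (not isolated), via 1-methoxyvinylzinc chloride 27 (not isolated)
Conditions: 25, t-BuLi, THF, −78 °C to 0 °C; ZnCl2, THF, 0 °C; then 24, Pd(PPh3)4 (5 mol %), THF, 40 °C; basic work-up, Et3N-deactivated SiO2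
Reagents that add atoms: none
Why: Negishi coupling of an alkenyl bromide with an alpha-alkoxyvinylzinc reagent (alpha-lithiation of the vinyl ether, then transmetalation) builds the diene under neutral anhydrous conditions that spare the enol ether and the remote stereocentre.

Step 16
Reactants: 18 2-ethynyl-5,6-dimethoxy-3-(methoxymethoxy)-7-(triisopropylsilyloxy)chromen-4-one; 28 (R)-2-methoxy-3-[3-methyl-2-(triethylsilyloxy)but-3-enyl]buta-1,3-diene
Product: 29 5,6-dimethoxy-2-{4-methoxy-5-[(R)-3-methyl-2-(triethylsilyloxy)but-3-enyl]cyclohexa-1,4-dien-1-yl}-3-(methoxymethoxy)-7-(triisopropylsilyloxy)chromen-4-one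
Conditions: 28 (3 equiv), Eu(fod)3 (10 mol %; fod = 6,6,7,7,8,8,8-heptafluoro-2,2-dimethyloctane-3,5-dionate), BHT (5 mol %), 4 Å MS, toluene (1.5 M), 90 °C, sealed tube, Ar; filtration through Et3N-deactivated SiO2
Reagents that add atoms: none
Why: Proposed new method: no 2-ethynylchromone has served as a Diels–Alder dienophile, the closest known reaction type being the cycloaddition of alkynyl ketones and propiolates with 2-alkoxybutadienes to 1-alkoxycyclohexa-1,4-dienes. The mechanism expected is a concerted, asynchronous, normal-electron-demand (4+2) cycloaddition between s-cis 28, whose HOMO is largest on the CH2 terminus of the enol ether, and the alkyne of 18, whose LUMO is largest on the terminal carbon because that carbon is the delta position of the vinylogous ynone C4=O/C3=C2/C≡C; ring B therefore closes in one intermolecular step as a six-membered carbocycle, with C5'–C6' forming ahead of C1'–C2'. The selectivity needed is regiochemical (methoxy carbon para and side chain meta to C1') and it rests on this matched polarisation, the strongly donating methoxy group overriding the weak opposite bias of the alkyl group on the adjacent diene carbon. Since O1 and the 3-OMOM group feed electron density into C2=C3 and so weaken the acceptor, Eu(fod)3 is added to bind the C4 carbonyl and 5-OMe oxygens and lower the LUMO; this neutral chelate is tolerated by enol ethers, acetals and silyl ethers, and excess diene at high concentration adds further rate. The temperature is capped at 90 °C because 28 also contains a 3-silyloxy-1,5-diene (C=C–CH2–CH(OTES)–C(CH3)=CH2) that can drain away by a Cope shift when heated harder, while the tetrasubstituted C2=C3 bond and the unactivated isopropenyl group are not competitive 2π partners. No stereocentre is created, and the R centre at C2'' lies outside the reacting array and is carried through unchanged.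

Step 17
Reactants: 29 5,6-dimethoxy-2-{4-methoxy-5-[(R)-3-methyl-2-(triethylsilyloxy)but-3-enyl]cyclohexa-1,4-dien-1-yl}-3-(methoxymethoxy)-7-(triisopropylsilyloxy)chromen-4-one
Product: 30 5,6-dimethoxy-3-(methoxymethoxy)-2-{4-methoxy-3-[(R)-3-methyl-2-(triethylsilyloxy)but-3-enyl]phenyl}-7-(triisopropylsilyloxy)chromen-4-one
Conditions: DDQ (1.1 equiv), toluene, 0 °C to rt
Reagents that add atoms: none
Why: DDQ dehydrogenation of a 1-methoxycyclohexa-1,4-diene (hydride abstraction from a doubly allylic CH2, then proton loss) is driven by aromatisation and should be far faster than any attack on the allylic silyl ether or the isopropenyl group.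

Step 18
Reactants: 30 5,6-dimethoxy-3-(methoxymethoxy)-2-{4-methoxy-3-[(R)-3-methyl-2-(triethylsilyloxy)but-3-enyl]phenyl}-7-(triisopropylsilyloxy)chromen-4-one
Product: 31 7-hydroxy-2-{3-[(R)-2-hydroxy-3-methylbut-3-enyl]-4-methoxyphenyl}-5,6-dimethoxy-3-(methoxymethoxy)chromen-4-one
Conditions: Bu4NF (2.5 equiv), AcOH (2.5 equiv), THF, 0 °C to rt
Reagents that add atoms: none
Why: Fluoride-induced cleavage of both Si–O bonds; the acetic acid buffer keeps the medium nearly neutral, and the C–O bond of the stereocentre is not involved.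

Step 19
Reactants: 31 7-hydroxy-2-{3-[(R)-2-hydroxy-3-methylbut-3-enyl]-4-methoxyphenyl}-5,6-dimethoxy-3-(methoxymethoxy)chromen-4-one
Product: 32 3,7-dihydroxy-2-{3-[(R)-2-hydroxy-3-methylbut-3-enyl]-4-methoxyphenyl}-5,6-dimethoxychromen-4-one (CNP0264719.1)
Conditions: HCl (0.5 M in MeOH), 35 °C
Reagents that add atoms: none
Why: Acid-catalysed acetal exchange removes the MOM group from the acidic 3-enol oxygen next to C4=O under conditions too mild to ionise the secondary allylic alcohol or protonate the isopropenyl group, so the R centre is retained.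

**Compound list**
1 | methyl glycolate | COC(=O)CO | starting material
2 | methyl 2-(methoxymethoxy)acetate | COCOCC(=O)OC | intermediate
3 | N-methoxy-2-(methoxymethoxy)-N-methylacetamide | COCOCC(=O)N(C)OC | intermediate
4 | 3-hydroxy-4,5-dimethoxybenzaldehyde | COc1cc(C=O)cc(O)c1OC | starting material
5 | 3,4-dimethoxy-5-(triisopropylsilyloxy)benzaldehyde | COc1cc(C=O)cc(O[Si](C(C)C)(C(C)C)C(C)C)c1OC | intermediate
6 | 3,4-dimethoxy-5-(triisopropylsilyloxy)phenyl formate | COc1cc(OC=O)cc(O[Si](C(C)C)(C(C)C)C(C)C)c1OC | intermediate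
7 | 3,4-dimethoxy-5-(triisopropylsilyloxy)phenol | COc1cc(O)cc(O[Si](C(C)C)(C(C)C)C(C)C)c1OC | intermediate
8 | 2-[3,4-dimethoxy-5-(triisopropylsilyloxy)phenoxy]tetrahydro-2H-pyran | COc1cc(OC2CCCCO2)cc(O[Si](C(C)C)(C(C)C)C(C)C)c1OC | intermediate
9 | [2,3-dimethoxy-6-(tetrahydropyran-2-yloxy)-4-(triisopropylsilyloxy)phenyl]lithium | COc1c([Li])c(OC2CCCCO2)cc(O[Si](C(C)C)(C(C)C)C(C)C)c1OC | intermediate
10 | 1-[2,3-dimethoxy-6-(tetrahydropyran-2-yloxy)-4-(triisopropylsilyloxy)phenyl]-2-(methoxymethoxy)ethanone | COc1c(C(=O)COCOC)c(OC2CCCCO2)cc(O[Si](C(C)C)(C(C)C)C(C)C)c1OC | intermediate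
11 | 1-[6-hydroxy-2,3-dimethoxy-4-(triisopropylsilyloxy)phenyl]-2-(methoxymethoxy)ethanone | COc1c(C(=O)COCOC)c(O)cc(O[Si](C(C)C)(C(C)C)C(C)C)c1OC | intermediate
12 | 3-(dimethylamino)-1-[6-hydroxy-2,3-dimethoxy-4-(triisopropylsilyloxy)phenyl]-2-(methoxymethoxy)prop-2-en-1-one | COc1c(C(=O)C(OCOC)=CN(C)C)c(O)cc(O[Si](C(C)C)(C(C)C)C(C)C)c1OC | intermediate
13 | 5,6-dimethoxy-3-(methoxymethoxy)-7-(triisopropylsilyloxy)chromen-4-one | COCOc1coc2cc(O[Si](C(C)C)(C(C)C)C(C)C)c(OC)c(OC)c2c1=O | intermediate
14 | [5,6-dimethoxy-3-(methoxymethoxy)-4-oxo-7-(triisopropylsilyloxy)chromen-2-yl]zinc chloride | COCOc1c([Zn]Cl)oc2cc(O[Si](C(C)C)(C(C)C)C(C)C)c(OC)c(OC)c2c1=O | intermediate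
15 | 2-iodo-5,6-dimethoxy-3-(methoxymethoxy)-7-(triisopropylsilyloxy)chromen-4-one | COCOc1c(I)oc2cc(O[Si](C(C)C)(C(C)C)C(C)C)c(OC)c(OC)c2c1=O | intermediate
16 | ethynyltrimethylsilane | C#C[Si](C)(C)C | starting material
17 | 5,6-dimethoxy-3-(methoxymethoxy)-7-(triisopropylsilyloxy)-2-[(trimethylsilyl)ethynyl]chromen-4-one | COCOc1c(C#C[Si](C)(C)C)oc2cc(O[Si](C(C)C)(C(C)C)C(C)C)c(OC)c(OC)c2c1=O | intermediate
18 | 2-ethynyl-5,6-dimethoxy-3-(methoxymethoxy)-7-(triisopropylsilyloxy)chromen-4-one | C#Cc1oc2cc(O[Si](C(C)C)(C(C)C)C(C)C)c(OC)c(OC)c2c(=O)c1OCOC | intermediate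
19 | methacrolein | C=C(C)C=O | starting material
20 | 2,3-dibromopropene | C=C(Br)CBr | starting material
21 | bis(2-bromoallyl)tin dibromide | C=C(Br)C[Sn](Br)(Br)CC(Br)=C | intermediate
22 | rac-5-bromo-2-methylhexa-1,5-dien-3-ol | C=C(C)C(O)CC(Br)=C | intermediate
23 | (R)-5-bromo-2-methylhexa-1,5-dien-3-ol | C=C(C)[C@H](O)CC(Br)=C | intermediate
24 | (R)-(5-bromo-2-methylhexa-1,5-dien-3-yloxy)triethylsilane | C=C(C)[C@H](O[Si](CC)(CC)CC)CC(Br)=C | intermediate
25 | methyl vinyl ether | C=COC | starting material
26 | 1-methoxyvinyllithium | [Li]C(=C)OC | intermediate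
27 | 1-methoxyvinylzinc chloride | Cl[Zn]C(=C)OC | intermediate
28 | (R)-2-methoxy-3-[3-methyl-2-(triethylsilyloxy)but-3-enyl]buta-1,3-diene | C=C(C)[C@H](O[Si](CC)(CC)CC)CC(=C)C(=C)OC | intermediate
29 | 5,6-dimethoxy-2-{4-methoxy-5-[(R)-3-methyl-2-(triethylsilyloxy)but-3-enyl]cyclohexa-1,4-dien-1-yl}-3-(methoxymethoxy)-7-(triisopropylsilyloxy)chromen-4-one | C=C(C)[C@H](O[Si](CC)(CC)CC)CC1=C(OC)CC=C(c2oc3cc(O[Si](C(C)C)(C(C)C)C(C)C)c(OC)c(OC)c3c(=O)c2OCOC)C1 | intermediate
30 | 5,6-dimethoxy-3-(methoxymethoxy)-2-{4-methoxy-3-[(R)-3-methyl-2-(triethylsilyloxy)but-3-enyl]phenyl}-7-(triisopropylsilyloxy)chromen-4-one | C=C(C)[C@H](O[Si](CC)(CC)CC)Cc1cc(-c2oc3cc(O[Si](C(C)C)(C(C)C)C(C)C)c(OC)c(OC)c3c(=O)c2OCOC)ccc1OC | intermediate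
31 | 7-hydroxy-2-{3-[(R)-2-hydroxy-3-methylbut-3-enyl]-4-methoxyphenyl}-5,6-dimethoxy-3-(methoxymethoxy)chromen-4-one | C=C(C)[C@H](O)Cc1cc(-c2oc3cc(O)c(OC)c(OC)c3c(=O)c2OCOC)ccc1OC | intermediate
32 | 3,7-dihydroxy-2-{3-[(R)-2-hydroxy-3-methylbut-3-enyl]-4-methoxyphenyl}-5,6-dimethoxychromen-4-one (CNP0264719.1) | C=C(C)[C@H](O)Cc1cc(-c2oc3cc(O)c(OC)c(OC)c3c(=O)c2O)ccc1OC | target

**Step count**
Total step count: 19.
Longest linear sequence: 13 steps, from 4 through steps 3–11 and 16–19.

**Three steps most likely to fail**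

1. Step 16 (bears the label "Proposed new method:").
   - Risk: the cycloaddition may be slower than the sigmatropic loss and self-condensation of the diene. The alkyl group of the diene may also erode the regiocontrol.
   - Fallback (known chemistry): ring B is bought as an arene and joined to C2 by Negishi cross-coupling. It sets out from 13 (with 19) and comes back to the route at 30.
   - Commercial 4-bromo-2-(bromomethyl)-1-methoxybenzene is treated with Zn dust and LiCl in THF to give 5-bromo-2-methoxybenzylzinc bromide F1.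
   - F1 adds to methacrolein 19 in the presence of MgCl2 to give racemic 1-(5-bromo-2-methoxyphenyl)-3-methylbut-3-en-2-ol F2.
   - Sharpless kinetic resolution (Ti(OiPr)4, L-(+)-DIPT, t-BuOOH, −20 °C) should leave (R)-1-(5-bromo-2-methoxyphenyl)-3-methylbut-3-en-2-ol F3.
   - TESCl and imidazole convert F3 into (R)-[1-(5-bromo-2-methoxyphenyl)-3-methylbut-3-en-2-yloxy]triethylsilane F4.
   - Compound 13 is zincated as in step 9 to 14, and 14 is coupled with F4 (Pd(OAc)2, SPhos, THF, 50 °C) to give 30 directly.

2. Step 15.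
   - Risk: hydrolysis or oligomerisation of the enol-ether diene during coupling and isolation, protonation of the methoxyvinylzinc reagent, or slow oxidative addition to the branched alkenyl bromide.
   - Fallback: the enol ether carbon is introduced as an ester and methylenated. It sets out from 24 and comes back at 28.
   - Palladium-catalysed methoxycarbonylation (PdCl2(PPh3)2, CO at 1 atm, MeOH, Et3N, DMF, 60 °C) gives methyl (R)-5-methyl-2-methylidene-4-(triethylsilyloxy)hex-5-enoate F5.
   - The ester carbonyl of F5 is methylenated with Cp2TiMe2 in toluene at 65 °C (Petasis olefination). This non-acidic reaction turns an acrylate directly into the 2-methoxydiene 28.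

3. Step 6.
   - Risk: incomplete metalation or metalation at the ring position next to the silyl ether, and proton transfer from the alpha-CH2 of amide 3 to the hindered aryllithium.
   - Fallback: the metal is placed by halogenation and halogen–metal exchange instead of C–H deprotonation. It sets out from 7 and comes back at 10.
   - Iodination of 7 with N-iodosuccinimide in MeCN at −20 °C should take place at the ortho position remote from the TIPS ether, giving 2-iodo-3,4-dimethoxy-5-(triisopropylsilyloxy)phenol F6.
   - Dihydropyran and PPTS give 2-[2-iodo-3,4-dimethoxy-5-(triisopropylsilyloxy)phenoxy]tetrahydro-2H-pyran F7.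
   - Iodine–magnesium exchange with iPrMgCl·LiCl in THF at −20 °C gives [2,3-dimethoxy-6-(tetrahydropyran-2-yloxy)-4-(triisopropylsilyloxy)phenyl]magnesium chloride F8.
   - F8 is less basic than the aryllithium, and its acylation with 3 gives 10.

**Further compounds**
F1 | step 16 | 5-bromo-2-methoxybenzylzinc bromide | COc1ccc(Br)cc1C[Zn]Br
F2 | step 16 | rac-1-(5-bromo-2-methoxyphenyl)-3-methylbut-3-en-2-ol | C=C(C)C(O)Cc1cc(Br)ccc1OC
F3 | step 16 | (R)-1-(5-bromo-2-methoxyphenyl)-3-methylbut-3-en-2-ol | C=C(C)[C@H](O)Cc1cc(Br)ccc1OC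
F4 | step 16 | (R)-[1-(5-bromo-2-methoxyphenyl)-3-methylbut-3-en-2-yloxy]triethylsilane | C=C(C)[C@H](O[Si](CC)(CC)CC)Cc1cc(Br)ccc1OC
F5 | step 15 | methyl (R)-5-methyl-2-methylidene-4-(triethylsilyloxy)hex-5-enoate | C=C(C)[C@H](O[Si](CC)(CC)CC)CC(=C)C(=O)OC
F6 | step 6 | 2-iodo-3,4-dimethoxy-5-(triisopropylsilyloxy)phenol | Oc1cc(O[Si](C(C)C)(C(C)C)C(C)C)c(OC)c(OC)c1I
F7 | step 6 | 2-[2-iodo-3,4-dimethoxy-5-(triisopropylsilyloxy)phenoxy]tetrahydro-2H-pyran | Ic1c(OC2CCCCO2)cc(O[Si](C(C)C)(C(C)C)C(C)C)c(OC)c1OC
F8 | step 6 | [2,3-dimethoxy-6-(tetrahydropyran-2-yloxy)-4-(triisopropylsilyloxy)phenyl]magnesium chloride | Cl[Mg]c1c(OC2CCCCO2)cc(O[Si](C(C)C)(C(C)C)C(C)C)c(OC)c1OC
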